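Ring B of the target is a 2-hydroxy-4-methoxy-6-pentylbenzoic acid whose C5 carries the diaryl ether oxygen, between the oxygenated C4 and the pentyl-bearing C6. At the dihydro level this ring is a cyclohexane-1,3-dione carboxylate, so C5 and C6 can come from the α- and β-carbons of an enone that already holds the ring A aryloxy group on its α-carbon. Dibenzyl malonate adds to the β-carbon (C1–C6) and the methyl ketone closes on a benzyl ester (C2–C3), building ring B with its full substitution in one operation. The precursor is a (Z)-3-aryloxynon-3-en-2-one made from O-benzylated methyl olivetolate; oxidation, methylation and hydrogenolysis finish the synthesis.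

Key step: step 4

Remark on the chemistry: ring B is numbered C1 (carboxyl-bearing), C2 (OH), C3 (H), C4 (OCH3), C5 (O-aryl), C6 (pentyl) throughout; the target is achiral and the three stereocentres made in step 4 are removed in step 5, so racemic material of any relative configuration is assumed to be acceptable.

Step 1
Reactants: 1 methyl olivetolate (methyl 2,4-dihydroxy-6-pentylbenzoate)
Product: 2 methyl 4-(benzyloxy)-2-hydroxy-6-pentylbenzoate
Conditions: BnBr (1.05 equiv), K2CO3 (1.1 equiv), acetone, reflux
Reagents that add atoms: benzyl bromide, BrCc1ccccc1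
Why: Williamson ether synthesis; the C2 hydroxyl is tied to the ester carbonyl by a hydrogen bond and is the less acidic one, so one equivalent of base and halide should alkylate only the C4 hydroxyl.

Step 2
Reactants: 2 methyl 4-(benzyloxy)-2-hydroxy-6-pentylbenzoate; 3 dimethyl (1-diazo-2-oxopropyl)phosphonate
Product: 4 methyl 4-(benzyloxy)-2-[1-(dimethoxyphosphoryl)-2-oxopropoxy]-6-pentylbenzoate (racemic)
Conditions: Rh2(OAc)4 (2 mol%), 3 added slowly, ClCH2CH2Cl, 80 °C
Reagents that add atoms: none
Why: Rhodium carbenoid O–H insertion: Rh2(OAc)4 turns the diazo ketophosphonate into an electrophilic carbenoid that inserts into the only free O–H of 2, which places the aryloxy group on an sp3 carbon without any substitution at an arene carbon; slow addition keeps carbene dimerization down, and the new stereocentre is racemic and is lost in step 3.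

Step 3
Reactants: 4 methyl 4-(benzyloxy)-2-[1-(dimethoxyphosphoryl)-2-oxopropoxy]-6-pentylbenzoate; 5 hexanal
Product: 6 methyl 4-(benzyloxy)-2-{[(3Z)-2-oxonon-3-en-3-yl]oxy}-6-pentylbenzoate
Conditions: hexanal (1.5 equiv), LiCl, DBU, CH3CN, 0 °C to rt
Reagents that add atoms: none
Why: Horner–Wadsworth–Emmons olefination under mild LiCl/amine conditions that tolerate the enolizable aldehyde; the ketone-stabilized phosphonate should give mainly the isomer with acetyl group and pentyl chain trans (Z by the sequence rule, aryloxy and pentyl cis), and either geometry is usable because both alkene carbons become sp3 in step 4.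

Step 4
Reactants: 6 methyl 4-(benzyloxy)-2-{[(3Z)-2-oxonon-3-en-3-yl]oxy}-6-pentylbenzoate; 7 dibenzyl malonate
Product: 9 benzyl 5-[5-(benzyloxy)-2-(methoxycarbonyl)-3-pentylphenoxy]-2-hydroxy-4-oxo-6-pentylcyclohex-2-ene-1-carboxylate (racemic; all-trans isomer drawn), via open-chain Michael adduct 8 (not isolated)
Conditions: 7 (1.2 equiv), KOC(CH3)3 (1.1 equiv), THF, 0 °C; then 6, rt to 60 °C; cold 1 M HCl work-up
Reagents that add atoms: none
Why: Potassium dibenzyl malonate adds in conjugate fashion to the β-carbon of enone 6 (bond C1–C6) and proton transfer gives adduct 8, in which the small equilibrium share of the terminal CH3-ketone enolate attacks one benzyl ester (bond C2–C3) and expels benzyloxide, which at once deprotonates the new 1,3-dione, so the delocalized dione enolate is the sink that pulls all equilibria forward. The closest known reaction is the Michael–Claisen (Michael–Dieckmann) annulation of malonic esters with non-3-en-2-one to 6-pentylcyclohexane-1,3-dione carboxylates, here run on an enone that bears an aryloxy group on its α-carbon. Ring B, the only ring formed, closes in the 6-exo-trig mode on the ester carbonyl. The stereocentres C1, C5 and C6 arise racemic; C1 and C5 are α to carbonyl groups and should equilibrate against C6 toward the all-equatorial, all-trans isomer, but no control is needed because step 5 flattens all three. The selectivity needed is closure from the methyl carbon with the aryloxy group retained: the C5 enolate can reach a malonate ester only through a four-membered ring, or the di-ortho-substituted ring A ester to give a non-enolizable β-diketone that reverts, and aryloxide could only be expelled by a carbanion at C6, which no carbonyl group acidifies, so E1cB loss is closed. KOC(CH3)3 is chosen because it deprotonates the malonate without exchanging the benzyl esters or the ring A methyl ester.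

Step 5
Reactants: 9 benzyl 5-[5-(benzyloxy)-2-(methoxycarbonyl)-3-pentylphenoxy]-2-hydroxy-4-oxo-6-pentylcyclohex-2-ene-1-carboxylate
Product: 10 benzyl 5-[5-(benzyloxy)-2-(methoxycarbonyl)-3-pentylphenoxy]-2,4-dihydroxy-6-pentylbenzoate
Conditions: Pd(OCOCF3)2 (5 mol%), 2-(dimethylamino)pyridine (10 mol%), O2 (1 atm), DMSO, 80 °C
Reagents that add atoms: none
Why: Aerobic palladium-catalysed dehydrogenation of a cyclohexanone-type substrate: a divalent palladium enolate at C1 undergoes β-hydride elimination of the C6 hydrogen, enolization then gives the aromatic resorcylate and O2 returns zerovalent palladium to the divalent state; the nearly neutral medium should leave the C5 aryloxy group and both benzyl groups in place.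

Step 6
Reactants: 10 benzyl 5-[5-(benzyloxy)-2-(methoxycarbonyl)-3-pentylphenoxy]-2,4-dihydroxy-6-pentylbenzoate
Product: 11 benzyl 5-[5-(benzyloxy)-2-(methoxycarbonyl)-3-pentylphenoxy]-2-hydroxy-4-methoxy-6-pentylbenzoate
Conditions: CH3I (1.2 equiv), K2CO3 (1.2 equiv), acetone, rt
Reagents that add atoms: iodomethane, CI
Why: Williamson O-methylation; the C2 hydroxyl is hydrogen-bonded to the benzyl ester carbonyl and stays protonated under K2CO3, so only the C4 phenoxide forms and is methylated, while the ring A phenol is still benzylated.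

Step 7
Reactants: 11 benzyl 5-[5-(benzyloxy)-2-(methoxycarbonyl)-3-pentylphenoxy]-2-hydroxy-4-methoxy-6-pentylbenzoate
Product: 12 epiphorellic acid 1 (2-hydroxy-5-[5-hydroxy-2-(methoxycarbonyl)-3-pentylphenoxy]-4-methoxy-6-pentylbenzoic acid)
Conditions: H2 (1 atm), 10% Pd/C, EtOAc–CH3OH, rt
Reagents that add atoms: none
Why: Catalytic hydrogenolysis cleaves the benzyl ether on ring A and the benzyl ester on ring B in one operation, while the methyl ester, the methyl ether and the diaryl ether are inert to H2 over palladium metal at room temperature.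

Compound list

1 | methyl olivetolate (methyl 2,4-dihydroxy-6-pentylbenzoate) | CCCCCc1cc(O)cc(O)c1C(=O)OC | starting material
2 | methyl 4-(benzyloxy)-2-hydroxy-6-pentylbenzoate | CCCCCc1cc(OCc2ccccc2)cc(O)c1C(=O)OC | intermediate
3 | dimethyl (1-diazo-2-oxopropyl)phosphonate | CC(=O)C(=[N+]=[N-])P(=O)(OC)OC | starting material
4 | methyl 4-(benzyloxy)-2-[1-(dimethoxyphosphoryl)-2-oxopropoxy]-6-pentylbenzoate (racemic) | CC(=O)C(Oc1cc(OCc2ccccc2)cc(CCCCC)c1C(=O)OC)P(=O)(OC)OC | intermediate
5 | hexanal | CCCCCC=O | starting material
6 | methyl 4-(benzyloxy)-2-{[(3Z)-2-oxonon-3-en-3-yl]oxy}-6-pentylbenzoate | CCCCC/C=C(\Oc1cc(OCc2ccccc2)cc(CCCCC)c1C(=O)OC)C(C)=O | intermediate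
7 | dibenzyl malonate | O=C(CC(=O)OCc1ccccc1)OCc1ccccc1 | starting material
8 | dibenzyl 2-{3-[5-(benzyloxy)-2-(methoxycarbonyl)-3-pentylphenoxy]-2-oxononan-4-yl}propanedioate (open-chain Michael adduct, racemic diastereomer mixture, not isolated) | CCCCCC(C(C(=O)OCc1ccccc1)C(=O)OCc1ccccc1)C(Oc1cc(OCc2ccccc2)cc(CCCCC)c1C(=O)OC)C(C)=O | intermediate
9 | benzyl 5-[5-(benzyloxy)-2-(methoxycarbonyl)-3-pentylphenoxy]-2-hydroxy-4-oxo-6-pentylcyclohex-2-ene-1-carboxylate (racemic; all-trans: ester at C1 trans to pentyl at C6, pentyl trans to aryloxy at C5) | O=C1C=C(O)[C@H](C(=O)OCc2ccccc2)[C@@H](CCCCC)[C@@H]1Oc1cc(OCc2ccccc2)cc(CCCCC)c1C(=O)OC | intermediate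
10 | benzyl 5-[5-(benzyloxy)-2-(methoxycarbonyl)-3-pentylphenoxy]-2,4-dihydroxy-6-pentylbenzoate | CCCCCc1cc(OCc2ccccc2)cc(Oc2c(O)cc(O)c(C(=O)OCc3ccccc3)c2CCCCC)c1C(=O)OC | intermediate
11 | benzyl 5-[5-(benzyloxy)-2-(methoxycarbonyl)-3-pentylphenoxy]-2-hydroxy-4-methoxy-6-pentylbenzoate | CCCCCc1cc(OCc2ccccc2)cc(Oc2c(OC)cc(O)c(C(=O)OCc3ccccc3)c2CCCCC)c1C(=O)OC | intermediate
12 | epiphorellic acid 1 (2-hydroxy-5-[5-hydroxy-2-(methoxycarbonyl)-3-pentylphenoxy]-4-methoxy-6-pentylbenzoic acid) | CCCCCc1cc(O)cc(Oc2c(OC)cc(O)c(C(=O)O)c2CCCCC)c1C(=O)OC | target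

Total step count: 7
Longest linear sequence: 7 steps (1 to 12)

Steps most likely to fail

Step 4. The conjugate addition to the hindered, donor-substituted enone may be slow, so that the α-aryloxy ketone enolate is diverted (attack on the ring A ester, retro-Michael reaction, ester exchange) before ring B closes. The fallback closes ring B from the other side with the classical acetoacetate/enoate Michael–Claisen pairing. Setting out from 2, Rh2(OAc)4-catalysed O–H insertion with methyl diazo(dimethoxyphosphoryl)acetate would give methyl 4-(benzyloxy)-2-[1-(dimethoxyphosphoryl)-2-methoxy-2-oxoethoxy]-6-pentylbenzoate F1. Horner–Wadsworth–Emmons reaction of F1 with hexanal 5 (LiCl, DBU, CH3CN) would give the α-aryloxy enoate methyl (2Z)-2-[5-(benzyloxy)-2-(methoxycarbonyl)-3-pentylphenoxy]oct-2-enoate F2. Benzyl acetoacetate with KOC(CH3)3 in THF would add through its central carbon to the β-carbon of F2 to give the open-chain adduct 1-benzyl 5-methyl 2-acetyl-4-[5-(benzyloxy)-2-(methoxycarbonyl)-3-pentylphenoxy]-3-pentylpentanedioate F3. The terminal methyl-ketone enolate of F3 then closes on the α-aryloxy methyl ester (bond C3–C4 in place of C2–C3) with loss of methanol. The route is rejoined at 9.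

Step 2. Capture of the rhodium carbenoid by the hindered, hydrogen-bonded C2 phenol may be slow, so that carbene dimerization or attack on the ester carbonyl oxygen or on the electron-rich ring takes over. The fallback makes the ether bond by SN2 opening of an epoxy ketone instead of carbene insertion. (E)-Non-3-en-2-one is epoxidized with H2O2/NaOH in CH3OH (Weitz–Scheffer epoxidation) to racemic trans-1-(3-pentyloxiran-2-yl)ethan-1-one F4. The caesium phenoxide of 2 (Cs2CO3, DMF, 60 °C) should open F4 at the carbon next to the ketone to give methyl 4-(benzyloxy)-2-[(4-hydroxy-2-oxononan-3-yl)oxy]-6-pentylbenzoate F5. F5 loses water by E1cB elimination under the same basic conditions to give the enone. The fallback sets out from 2, bypasses 4 and step 3, and comes back at 6.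

Step 5. Aromatization may proceed by elimination of the ring A phenol from C5 instead of by dehydrogenation, or the chelating dione may stall palladium turnover. The fallback replaces catalytic dehydrogenation by halogenation–dehydrohalogenation. Setting out from 9, N-bromosuccinimide (1 equiv, CH2Cl2, 0 °C) should brominate the doubly activated C3 to give benzyl 5-[5-(benzyloxy)-2-(methoxycarbonyl)-3-pentylphenoxy]-3-bromo-2-hydroxy-4-oxo-6-pentylcyclohex-2-ene-1-carboxylate F6. Heating F6 with LiBr and Li2CO3 in DMF should ionize bromide from the bis-enol form and remove the C6 proton, so that HBr is lost and the ring tautomerizes to the resorcylate with the aryloxy group still on C5. The route is rejoined at 10.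

Further compounds

F1 | step 4 | methyl 4-(benzyloxy)-2-[1-(dimethoxyphosphoryl)-2-methoxy-2-oxoethoxy]-6-pentylbenzoate (racemic) | COC(=O)C(Oc1cc(OCc2ccccc2)cc(CCCCC)c1C(=O)OC)P(=O)(OC)OC
F2 | step 4 | methyl (2Z)-2-[5-(benzyloxy)-2-(methoxycarbonyl)-3-pentylphenoxy]oct-2-enoate | CCCCC/C=C(\Oc1cc(OCc2ccccc2)cc(CCCCC)c1C(=O)OC)C(=O)OC
F3 | step 4 | 1-benzyl 5-methyl 2-acetyl-4-[5-(benzyloxy)-2-(methoxycarbonyl)-3-pentylphenoxy]-3-pentylpentanedioate (racemic diastereomer mixture) | CCCCCC(C(C(C)=O)C(=O)OCc1ccccc1)C(Oc1cc(OCc2ccccc2)cc(CCCCC)c1C(=O)OC)C(=O)OC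
F4 | step 2 | trans-1-(3-pentyloxiran-2-yl)ethan-1-one (racemic) | CCCCC[C@@H]1O[C@H]1C(C)=O
F5 | step 2 | methyl 4-(benzyloxy)-2-[(4-hydroxy-2-oxononan-3-yl)oxy]-6-pentylbenzoate (racemic; configuration at both centres lost on dehydration) | CCCCCC(O)C(Oc1cc(OCc2ccccc2)cc(CCCCC)c1C(=O)OC)C(C)=O
F6 | step 5 | benzyl 5-[5-(benzyloxy)-2-(methoxycarbonyl)-3-pentylphenoxy]-3-bromo-2-hydroxy-4-oxo-6-pentylcyclohex-2-ene-1-carboxylate (racemic; all-trans drawn) | O=C1C(Br)=C(O)[C@H](C(=O)OCc2ccccc2)[C@@H](CCCCC)[C@@H]1Oc1cc(OCc2ccccc2)cc(CCCCC)c1C(=O)OC
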